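**Plan**

- Cuts: ring C is opened at O1–C2 (a ring A phenol adding to a C2 methyl enol ether with loss of MeOH), then C4–C4a is cut between a lithiated phloroglucinol tris(methoxymethyl) ether and an N-methoxy-N-methylamide holding C4, C3–OMe, C2 and ring B with its prenyl ether. The amide is cut at C2–C3 (acylation of a methoxyacetamide enolate) and at the enol O–CH3 bond.
- Enabling feature: C4a lies between the oxygen-bearing carbons C5 and C8a, and ring A also carries oxygen at C7. Without C4, ring A is therefore a threefold-symmetric 1,3,5-trioxygenated benzene with one kind of C–H, each flanked by two directing acetal oxygens. Whichever ortho oxygen closes becomes O1; the other two end as 5-OH and 7-OH.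
- Forward order: rings A and B are bought (phloroglucinol, methyl 4-hydroxybenzoate). C2–C3 is made first, the finished C4–C3–C2–ring B chain is joined to ring A at C4–C4a, and ring C closes last.
- Stereochemistry: the target has no stereocentre. The C2=C3 enol ether geometry of the intermediates is erased when C2 becomes tetrahedral during ring closure.

Key step: step 7

Assumption: enol ethers 12 and 15 are drawn as E isomers; the geometry is not controlled deliberately and the Z isomers, alone or in admixture, would serve equally.

**Step 1**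
Reactants: 1 phloroglucinol
Product: 2 1,3,5-tris(methoxymethoxy)benzene
Conditions: NaH (3.6 equiv), MOMCl (3.6 equiv), DMF, 0 °C to rt
Reagents that add atoms: chloromethyl methyl ether (MOMCl), COCCl
Why: O-alkylation of the sodium phenoxides by the reactive α-chloro ether (Williamson-type acetal formation) is the standard methoxymethyl protection of phenols and should give the symmetric tris-acetal.

**Step 2**
Reactants: 3 methyl 4-hydroxybenzoate; 4 prenyl bromide (1-bromo-3-methylbut-2-ene)
Product: 5 methyl 4-(3-methylbut-2-enyloxy)benzoate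
Conditions: K2CO3, acetone, reflux
Reagents that add atoms: none
Why: Williamson ether synthesis, in which the phenoxide (made acidic enough for K2CO3 by the para ester) displaces bromide from the primary allylic bromide by SN2.

**Step 3**
Reactants: 5 methyl 4-(3-methylbut-2-enyloxy)benzoate
Product: 6 4-(3-methylbut-2-enyloxy)benzoic acid
Conditions: NaOH, MeOH–THF–H2O, 60 °C; then 1 M HCl to pH 3, 0 °C
Reagents that add atoms: sodium hydroxide, [Na+].[OH-]
Why: Saponification of the methyl ester leaves the allyl aryl ether untouched, and the brief cold acidification should only protonate the carboxylate.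

**Step 4**
Reactants: 7 methyl methoxyacetate
Product: 8 N,2-dimethoxy-N-methylacetamide
Conditions: MeNH(OMe)·HCl (1.5 equiv), i-PrMgCl (3.0 equiv), THF, −20 to 0 °C
Reagents that add atoms: N,O-dimethylhydroxylamine hydrochloride, CNOC.Cl
Why: Aminolysis of an unhindered ester by the chloromagnesium amide of MeNH(OMe) is the standard ester-to-N-methoxy-N-methylamide conversion, its tetrahedral adduct holding until work-up.

**Step 5**
Reactants: 6 4-(3-methylbut-2-enyloxy)benzoic acid; 8 N,2-dimethoxy-N-methylacetamide
Product: 11 N,2-dimethoxy-N-methyl-3-[4-(3-methylbut-2-enyloxy)phenyl]-3-oxopropanamide (racemic at C2), via acyl imidazolide 9 (not isolated), via lithium enolate 10 (not isolated)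
Conditions: 6, 1,1'-carbonyldiimidazole (1.05 equiv), THF, rt; added to 8 (3.3 equiv)/LiN(i-Pr)2 (3.2 equiv), THF, −78 to −40 °C; aq. NH4Cl
Reagents that add atoms: none
Why: Crossed Claisen-type C-acylation of a preformed amide lithium enolate by an acyl imidazolide, in which the excess enolate absorbs the imidazole N–H and the acidic proton of the 1,3-dicarbonyl product, so the new ketone is protected as its enolate from a second attack.

**Step 6**
Reactants: 11 N,2-dimethoxy-N-methyl-3-[4-(3-methylbut-2-enyloxy)phenyl]-3-oxopropanamide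
Product: 12 (E)-N,2,3-trimethoxy-N-methyl-3-[4-(3-methylbut-2-enyloxy)phenyl]prop-2-enamide
Conditions: Cs2CO3 (1.5 equiv), Me2SO4 (1.2 equiv), DMF, 0 °C to rt
Reagents that add atoms: dimethyl sulfate, COS(=O)(=O)OC
Why: O-alkylation of the loosely paired cesium enolate of a 2-substituted 1,3-dicarbonyl compound by the hard electrophile Me2SO4 in a dipolar aprotic solvent, reaction at carbon being disfavoured because it would build a quaternary centre.

**Step 7**
Reactants: 2 1,3,5-tris(methoxymethoxy)benzene; 12 (E)-N,2,3-trimethoxy-N-methyl-3-[4-(3-methylbut-2-enyloxy)phenyl]prop-2-enamide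
Product: 15 (E)-2,3-dimethoxy-3-[4-(3-methylbut-2-enyloxy)phenyl]-1-[2,4,6-tris(methoxymethoxy)phenyl]prop-2-en-1-one, via aryllithium 13 (not isolated), via lithium hemiaminal chelate 14 (not isolated)
Conditions: 2 (1.3 equiv), n-BuLi (1.2 equiv), THF, 0 °C, 1 h; then 12 (1.0 equiv), −78 to 0 °C; aq. NH4Cl
Reagents that add atoms: none
Why: n-BuLi, held by two flanking methoxymethoxy groups, removes the proton between them (directed ortho-metalation; the three ring C–H of 2 are equivalent, so only aryllithium 13 can form), and 13 adds to the amide carbonyl of 12 to give the five-membered N-methoxy lithium chelate 14, which releases ketone 15 only on aqueous quench, so a second addition is excluded. The closest known reaction type is the Weinreb ketone synthesis with ortho-lithiated polyalkoxybenzenes and with β-alkoxyacrylic N-methoxy-N-methylamides, which give β-alkoxy enones by carbonyl addition. The step forms the C4–C4a bond only: no ring is closed, no stereocentre is created, and the C2=C3 geometry of 12 is carried through unchanged. The selectivity needed is carbonyl addition over attack at the future C2 and over metalation of the prenyl ether; the first is secured by lithium chelation at the N-methoxy amide and by C2 being fully substituted and electron-rich through its methoxy and aryl donors, the second by using slightly less n-BuLi than 2 so that no alkyllithium remains when 12 is added at −78 °C.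

**Step 8**
Reactants: 15 (E)-2,3-dimethoxy-3-[4-(3-methylbut-2-enyloxy)phenyl]-1-[2,4,6-tris(methoxymethoxy)phenyl]prop-2-en-1-one
Product: 17 5,7-dihydroxy-3-methoxy-2-[4-(3-methylbut-2-enyloxy)phenyl]-4H-chromen-4-one (5,7-dihydroxy-3-methoxy-4'-prenyloxyflavone), via triphenol 16 (not isolated)
Conditions: conc. HCl (to ca. 0.5 M), MeOH–THF 4:1, 0 °C to rt
Reagents that add atoms: none
Why: Acid-catalysed transacetalisation to MeOH removes the three methoxymethyl groups, and an ortho phenol of 16 adds to C2 of the protonated vinylogous ester (6-endo-trig oxa-Michael addition) and MeOH is expelled to give the 4-pyranone, a chromone-forming addition–elimination known for 2-hydroxyaryl β-alkoxy and β-amino enones, with the acid kept dilute and cool to spare the prenyl ether.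

**Compound list**

1 | phloroglucinol | Oc1cc(O)cc(O)c1 | starting material
2 | 1,3,5-tris(methoxymethoxy)benzene | COCOc1cc(OCOC)cc(OCOC)c1 | intermediate
3 | methyl 4-hydroxybenzoate | COC(=O)c1ccc(O)cc1 | starting material
4 | prenyl bromide (1-bromo-3-methylbut-2-ene) | CC(C)=CCBr | starting material
5 | methyl 4-(3-methylbut-2-enyloxy)benzoate | COC(=O)c1ccc(OCC=C(C)C)cc1 | intermediate
6 | 4-(3-methylbut-2-enyloxy)benzoic acid | OC(=O)c1ccc(OCC=C(C)C)cc1 | intermediate
7 | methyl methoxyacetate | COCC(=O)OC | starting material
8 | N,2-dimethoxy-N-methylacetamide | COCC(=O)N(C)OC | intermediate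
9 | (imidazol-1-yl)[4-(3-methylbut-2-enyloxy)phenyl]methanone (acyl imidazolide; formed in the flask, not isolated) | O=C(c1ccc(OCC=C(C)C)cc1)n1ccnc1 | intermediate
10 | lithium (Z)-2-methoxy-1-[methoxy(methyl)amino]ethenolate (enolate of 8; formed in the flask, not isolated) | [Li]O/C(N(C)OC)=C\OC | intermediate
11 | N,2-dimethoxy-N-methyl-3-[4-(3-methylbut-2-enyloxy)phenyl]-3-oxopropanamide (racemic) | CON(C)C(=O)C(OC)C(=O)c1ccc(OCC=C(C)C)cc1 | intermediate
12 | (E)-N,2,3-trimethoxy-N-methyl-3-[4-(3-methylbut-2-enyloxy)phenyl]prop-2-enamide | CON(C)C(=O)/C(OC)=C(\OC)c1ccc(OCC=C(C)C)cc1 | intermediate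
13 | 2,4,6-tris(methoxymethoxy)phenyllithium (formed in the flask, not isolated) | [Li]c1c(OCOC)cc(OCOC)cc1OCOC | intermediate
14 | lithium (E)-2,3-dimethoxy-1-[methoxy(methyl)amino]-3-[4-(3-methylbut-2-enyloxy)phenyl]-1-[2,4,6-tris(methoxymethoxy)phenyl]prop-2-en-1-olate (racemic chelate; formed in the flask, not isolated) | COCOc1cc(OCOC)c(C(O[Li])(N(C)OC)/C(OC)=C(\OC)c2ccc(OCC=C(C)C)cc2)c(OCOC)c1 | intermediate
15 | (E)-2,3-dimethoxy-3-[4-(3-methylbut-2-enyloxy)phenyl]-1-[2,4,6-tris(methoxymethoxy)phenyl]prop-2-en-1-one | COCOc1cc(OCOC)c(C(=O)/C(OC)=C(\OC)c2ccc(OCC=C(C)C)cc2)c(OCOC)c1 | intermediate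
16 | (E)-2,3-dimethoxy-3-[4-(3-methylbut-2-enyloxy)phenyl]-1-(2,4,6-trihydroxyphenyl)prop-2-en-1-one (formed in the flask, not isolated) | Oc1cc(O)c(C(=O)/C(OC)=C(\OC)c2ccc(OCC=C(C)C)cc2)c(O)c1 | intermediate
17 | 5,7-dihydroxy-3-methoxy-2-[4-(3-methylbut-2-enyloxy)phenyl]-4H-chromen-4-one | COc1c(-c2ccc(OCC=C(C)C)cc2)oc2cc(O)cc(O)c2c1=O | target

**Step count**

Total: 8 steps. Longest linear sequence: 6 steps (steps 2, 3, 5, 6, 7, 8 from methyl 4-hydroxybenzoate).

**Steps most likely to fail**

Step 7. What may go wrong: slow or incomplete carbonyl addition, because a 2,6-disubstituted aryllithium meets an α-substituted, donor-deactivated amide, so that proton transfer or attack at C2 takes over on warming. Fallback, setting out from 12: reduction with i-Bu2AlH in THF at −78 °C should give (E)-2,3-dimethoxy-3-[4-(3-methylbut-2-enyloxy)phenyl]prop-2-enal F1. This smaller and more electrophilic acceptor should take up aryllithium 13 (from 2 and n-BuLi as in step 7) at −78 °C to give racemic (E)-2,3-dimethoxy-3-[4-(3-methylbut-2-enyloxy)phenyl]-1-[2,4,6-tris(methoxymethoxy)phenyl]prop-2-en-1-ol F2. Oxidation of this benzylic, allylic alcohol with MnO2 in CH2Cl2 comes back to the route at 15. The same C4–C4a bond is formed by the same aryllithium; only the oxidation level of the acceptor changes.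

Step 8. What may go wrong: acid ionisation of the allylic aryl ether (loss of the prenyl group as an allyl cation, or addition of HCl or MeOH across its alkene) competing with acetal cleavage. Fallback, setting out from 15: the aryl methoxymethyl ethers are cleaved without Brønsted acid by Me3SiOTf and 2,2'-bipyridyl in CH2Cl2 at 0 °C, which should convert them into (E)-2,3-dimethoxy-3-[4-(3-methylbut-2-enyloxy)phenyl]-1-[2,4,6-tris(trimethylsilyloxy)phenyl]prop-2-en-1-one F3. Water then hydrolyses the silyl ethers to triphenol 16, here isolated. Ring C is closed separately with K2CO3 in MeOH at rt by phenoxide addition to C2 and loss of methoxide, coming back to the route at 17.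

Step 6. What may go wrong: methylation at carbon competing with methylation at the enolate oxygen. Fallback, setting out from 11: silylation with t-BuMe2SiOTf and Et3N in CH2Cl2 at 0 °C, which takes place at oxygen only, should give (E)-3-(tert-butyldimethylsilyloxy)-N,2-dimethoxy-N-methyl-3-[4-(3-methylbut-2-enyloxy)phenyl]prop-2-enamide F4. Aryllithium 13 is added as in step 7 to give, after quench, (E)-3-(tert-butyldimethylsilyloxy)-2-methoxy-3-[4-(3-methylbut-2-enyloxy)phenyl]-1-[2,4,6-tris(methoxymethoxy)phenyl]prop-2-en-1-one F5. Under the conditions of step 8 the silyl enol ether and the acetals are cleaved, and the liberated 2-methoxy-1,3-diketone should cyclodehydrate with an ortho phenol, coming back to the route at 17.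

**Further compounds**

F1 | step 7 | (E)-2,3-dimethoxy-3-[4-(3-methylbut-2-enyloxy)phenyl]prop-2-enal | O=C/C(OC)=C(\OC)c1ccc(OCC=C(C)C)cc1
F2 | step 7 | (E)-2,3-dimethoxy-3-[4-(3-methylbut-2-enyloxy)phenyl]-1-[2,4,6-tris(methoxymethoxy)phenyl]prop-2-en-1-ol (racemic) | COCOc1cc(OCOC)c(C(O)/C(OC)=C(\OC)c2ccc(OCC=C(C)C)cc2)c(OCOC)c1
F3 | step 8 | (E)-2,3-dimethoxy-3-[4-(3-methylbut-2-enyloxy)phenyl]-1-[2,4,6-tris(trimethylsilyloxy)phenyl]prop-2-en-1-one | C[Si](C)(C)Oc1cc(O[Si](C)(C)C)c(C(=O)/C(OC)=C(\OC)c2ccc(OCC=C(C)C)cc2)c(O[Si](C)(C)C)c1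
F4 | step 6 | (E)-3-(tert-butyldimethylsilyloxy)-N,2-dimethoxy-N-methyl-3-[4-(3-methylbut-2-enyloxy)phenyl]prop-2-enamide | CON(C)C(=O)/C(OC)=C(\O[Si](C)(C)C(C)(C)C)c1ccc(OCC=C(C)C)cc1
F5 | step 6 | (E)-3-(tert-butyldimethylsilyloxy)-2-methoxy-3-[4-(3-methylbut-2-enyloxy)phenyl]-1-[2,4,6-tris(methoxymethoxy)phenyl]prop-2-en-1-one | COCOc1cc(OCOC)c(C(=O)/C(OC)=C(\O[Si](C)(C)C(C)(C)C)c2ccc(OCC=C(C)C)cc2)c(OCOC)c1
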